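Everything rests on cutting the C3–C4 bond of ring A. C4, the only oxidised carbon of ring A, is bonded to ring-fusion C5, and C2–C3 is a bare two-carbon arm on quaternary C1, so ring A unfolds to a 4-pentenal: formyl on C5, vinyl on C1 of a ring B cycloheptene. Rhodium-catalysed hydroacylation closes ring A as the C4 ketone in one operation and leaves the C6 silyl ether and C8=C9 untouched. In the precursor, C1, C5 and C6 come from one chelate-controlled dianionic ester-enolate Claisen rearrangement and ring B from ring-closing metathesis, so C5 does not depend on a methyl-versus-vinyl facial bias.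

Key step: step 10

Remark on numbering: C1 is the quaternary ring-fusion carbon (CH3), C2 and C3 the CH2 carbons of ring A, C4 the carbinol carbon, C5 the ring-fusion CH, C6 the benzoyloxy carbon, C7 CH2, C8 and C9 the epoxide carbons (CH3 on C8), C10 CH2; ring A is five-membered and ring B seven-membered. These labels are kept for all intermediates, acyclic ones included; β is the face of the C1 methyl group; TBS is tert-butyldimethylsilyl.

Remark on supply: ethyl (R)-4-chloro-3-hydroxybutanoate and pent-1-en-4-yne are taken as purchasable.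

Step 1
Reactants: 1 ethyl (R)-4-chloro-3-hydroxybutanoate
Product: 2 ethyl (R)-3,4-epoxybutanoate
Conditions: Ag2O, 1,2-dimethoxyethane, 60 °C
Reagents that add atoms: none
Why: Silver-assisted intramolecular Williamson ring closure of the chlorohydrin under non-basic conditions should give the epoxide without touching the carbinol centre and without the base-induced isomerisation to the 4-hydroxycrotonate.

Step 2
Reactants: 2 ethyl (R)-3,4-epoxybutanoate; 3 isopropenylmagnesium bromide
Product: 4 ethyl (S)-3-hydroxy-5-methylhex-5-enoate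
Conditions: CH2=C(CH3)MgBr, CuI (10 mol %), THF, −40 °C
Reagents that add atoms: isopropenylmagnesium bromide (3), C=C(C)[Mg]Br
Why: Copper-catalysed Grignard opening of a terminal epoxide takes place at the CH2 terminus faster than addition to the ester at low temperature, so the future C6 carbinol centre is carried over unchanged (the descriptor becomes S only through the change in priorities).

Step 3
Reactants: 5 pent-1-en-4-yne; 6 trimethylaluminium; 7 formaldehyde (as paraformaldehyde)
Product: 9 (2E)-3-methylhexa-2,5-dien-1-ol, via alkenylalane 8 (not isolated)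
Conditions: AlMe3, Cp2ZrCl2 (20 mol %), CH2Cl2, 0 °C to rt; then (CH2O)n, THF, 0 °C to rt
Reagents that add atoms: trimethylaluminium (6), C[Al](C)C; formaldehyde (7), C=O
Why: Negishi zirconium-catalysed carboalumination adds CH3 and aluminium syn across the alkyne with aluminium on the terminal carbon, and the alkenyl–aluminium bond is hydroxymethylated with retention, which fixes the E geometry (CH3 cis to CH2OH) that the later rearrangement needs.

Step 4
Reactants: 4 ethyl (S)-3-hydroxy-5-methylhex-5-enoate; 9 (2E)-3-methylhexa-2,5-dien-1-ol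
Product: 10 (2E)-3-methylhexa-2,5-dien-1-yl (3S)-3-hydroxy-5-methylhex-5-enoate
Conditions: Ti(OEt)4 (20 mol %), toluene, 90 °C, ethanol distilled off
Reagents that add atoms: (2E)-3-methylhexa-2,5-dien-1-ol (9), C=CC/C(C)=C/CO
Why: Titanate-catalysed transesterification is neutral enough for a β-hydroxy ester and a skipped diene and is driven by removal of ethanol.

Step 5
Reactants: 10 (2E)-3-methylhexa-2,5-dien-1-yl (3S)-3-hydroxy-5-methylhex-5-enoate
Product: 12 (2S,3S)-3-ethenyl-2-[(1S)-1-hydroxy-3-methylbut-3-en-1-yl]-3-methylhex-5-enoic acid, via dilithium enolate 11 (not isolated)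
Conditions: LiN(iPr)2 (2.3 equiv), THF, −78 °C to 50 °C; 1 M HCl
Reagents that add atoms: none
Why: In this ester-enolate Claisen rearrangement of a β-hydroxy ester dianion, lithium chelation between the C6 alkoxide and the enolate oxygen fixes the enolate geometry and prevents β-elimination, the allyl unit reaches C5 anti to the C7 branch of the chelate (the sense of a Fráter–Seebach alkylation) and so sets C5 against C6, and the chair transition state with the E alkene (C10 arm equatorial) sets quaternary C1 against C5 and forms the C5–C1 bond with the vinyl group in place.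

Step 6
Reactants: 12 (2S,3S)-3-ethenyl-2-[(1S)-1-hydroxy-3-methylbut-3-en-1-yl]-3-methylhex-5-enoic acid
Product: 14 (2S,3S)-2-[(1S)-1-(TBS-oxy)-3-methylbut-3-en-1-yl]-3-ethenyl-3-methylhex-5-enoic acid, via bis-silyl derivative 13 (not isolated)
Conditions: TBSOTf (2.5 equiv), 2,6-lutidine, CH2Cl2, 0 °C; then K2CO3, MeOH/H2O, rt; 1 M HCl to pH 3
Reagents that add atoms: tert-butyldimethylsilyl trifluoromethanesulfonate, CC(C)(C)[Si](C)(C)OS(=O)(=O)C(F)(F)F
Why: The silyl triflate silylates both the hindered secondary C6 hydroxyl and the carboxyl group, and only the labile silyl ester is cleaved by mild carbonate methanolysis.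

Step 7
Reactants: 14 (2S,3S)-2-[(1S)-1-(TBS-oxy)-3-methylbut-3-en-1-yl]-3-ethenyl-3-methylhex-5-enoic acid
Product: 15 (2R,3S)-2-[(1S)-1-(TBS-oxy)-3-methylbut-3-en-1-yl]-3-ethenyl-3-methylhex-5-en-1-ol
Conditions: LiAlH4, THF, 0 °C to rt
Reagents that add atoms: none
Why: Hydride reduction of the carboxylic acid gives the primary C4 alcohol while isolated alkenes and the secondary silyl ether are inert.

Step 8
Reactants: 15 (2R,3S)-2-[(1S)-1-(TBS-oxy)-3-methylbut-3-en-1-yl]-3-ethenyl-3-methylhex-5-en-1-ol
Product: 16 [(1R,2S,7S)-7-(TBS-oxy)-2-ethenyl-2,5-dimethylcyclohept-4-en-1-yl]methanol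
Conditions: RuCl2(=CHPh)(PCy3)(H2IMes) (second-generation Grubbs catalyst, 5 mol %), CH2Cl2 (5 mM), 40 °C
Reagents that add atoms: none
Why: In this ring-closing metathesis the catalyst loads on the unhindered allyl terminus (C9) and closes onto the 1,1-disubstituted C8 alkene to give ring B with the trisubstituted C8=C9 bond, whereas the vinyl group on quaternary C1 is too hindered to initiate or to pair with the 1,1-disubstituted alkene.

Step 9
Reactants: 16 [(1R,2S,7S)-7-(TBS-oxy)-2-ethenyl-2,5-dimethylcyclohept-4-en-1-yl]methanol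
Product: 17 (1S,2S,7S)-7-(TBS-oxy)-2-ethenyl-2,5-dimethylcyclohept-4-ene-1-carbaldehyde
Conditions: Dess–Martin periodinane, CH2Cl2, 0 °C to rt
Reagents that add atoms: none
Why: Dess–Martin oxidation gives the aldehyde under near-neutral conditions, so C5 should not epimerise and the β-silyloxy group should not be eliminated.

Step 10
Reactants: 17 (1S,2S,7S)-7-(TBS-oxy)-2-ethenyl-2,5-dimethylcyclohept-4-ene-1-carbaldehyde
Product: 18 (3aR,8S,8aS)-8-(TBS-oxy)-3a,6-dimethyl-3,3a,4,7,8,8a-hexahydroazulen-1(2H)-one
Conditions: [Rh(nbd)(dppe)]BF4 (5 mol %), H2 then Ar purge, CH2Cl2, 25 °C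
Reagents that add atoms: none
Why: The cationic rhodium–dppe fragment, freed of norbornadiene by hydrogenation, adds oxidatively to the formyl C4–H bond (monovalent to trivalent rhodium), the C1 vinyl group inserts into Rh–H with rhodium ending on terminal C3, and the six-membered acyl rhodacycle (Rh, C4, C5, C1, C2, C3) forms C3–C4 by reductive elimination. The closest known reaction type is the cationic rhodium–diphosphine cyclisation of 4-pentenals to cyclopentanones, which accepts substituents at the 2- and 3-positions. Ring A closes in a formally 5-endo-trig mode with respect to the vinyl group (both alkene carbons become ring atoms), which the metallacycle makes possible. No stereocentre is created: C1 and C5 are carried over, and the trans ring fusion follows from the trans arrangement of formyl and vinyl on ring B, which can both sit pseudo-equatorial. The step needs acyl transfer to the terminal vinyl carbon, cyclisation faster than decarbonylation, no reaction at C8=C9 and no epimerisation at C5; the tether length, the gem-disubstituted C1 and the branch at C5, the low reactivity of a trisubstituted alkene toward hydrometallation and the base-free medium secure these.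

Step 11
Reactants: 18 (3aR,8S,8aS)-8-(TBS-oxy)-3a,6-dimethyl-3,3a,4,7,8,8a-hexahydroazulen-1(2H)-one; 19 isopropylmagnesium chloride
Product: 20 (1R,3aR,8S,8aS)-8-(TBS-oxy)-3a,6-dimethyl-1-(propan-2-yl)-1,2,3,3a,4,7,8,8a-octahydroazulen-1-ol
Conditions: iPrMgCl, CeCl3, THF, −78 °C to 0 °C
Reagents that add atoms: isopropylmagnesium chloride (19), CC(C)[Mg]Cl
Why: The weakly basic organocerium reagent should add to the carbonyl group instead of enolising or reducing the ketone, and it should enter C4 from the α face, anti to the axial C1 methyl group and to the C5–C6 bond, so that the new hydroxyl is β (4R).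

Step 12
Reactants: 20 (1R,3aR,8S,8aS)-8-(TBS-oxy)-3a,6-dimethyl-1-(propan-2-yl)-1,2,3,3a,4,7,8,8a-octahydroazulen-1-ol
Product: 21 (1R,3aR,8S,8aS)-3a,6-dimethyl-1-(propan-2-yl)-1,2,3,3a,4,7,8,8a-octahydroazulene-1,8-diol
Conditions: Bu4NF, THF, 50 °C
Reagents that add atoms: none
Why: Fluoride-induced desilylation frees the C6 hydroxyl while the tertiary alcohol and the alkene are inert.

Step 13
Reactants: 21 (1R,3aR,8S,8aS)-3a,6-dimethyl-1-(propan-2-yl)-1,2,3,3a,4,7,8,8a-octahydroazulene-1,8-diol
Product: 22 (1R,4R,5S,6S,8R,9S)-8α,9α-epoxide of 21 (4β,6α-diol; core numbering)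
Conditions: VO(acac)2 (5 mol %), t-BuOOH, CH2Cl2, 0 °C to rt
Reagents that add atoms: tert-butyl hydroperoxide, CC(C)(C)OO
Why: In this vanadium-catalysed hydroxyl-directed epoxidation the α-oriented C6 hydroxyl, homoallylic to C8=C9, binds the vanadium alkyl peroxide and delivers oxygen to its own face, which is also the face away from the C1 methyl group, setting C8 (R) and C9 (S).

Step 14
Reactants: 22 (1R,4R,5S,6S,8R,9S)-8α,9α-epoxide of 21; 23 benzoyl chloride
Product: 24 CNP0340059.1, the C6 benzoate of 22
Conditions: BzCl, pyridine, DMAP (10 mol %), CH2Cl2, 0 °C to rt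
Reagents that add atoms: benzoyl chloride (23), O=C(Cl)c1ccccc1
Why: DMAP-catalysed acylation should take place only at the secondary C6 hydroxyl, the tertiary C4 hydroxyl being too hindered, and the amine-buffered medium leaves the epoxide intact.

Compound list

1 | ethyl (R)-4-chloro-3-hydroxybutanoate | ClC[C@H](O)CC(=O)OCC | starting material
2 | ethyl (R)-3,4-epoxybutanoate | C1O[C@@H]1CC(=O)OCC | intermediate
3 | isopropenylmagnesium bromide | C=C(C)[Mg]Br | starting material
4 | ethyl (S)-3-hydroxy-5-methylhex-5-enoate | C=C(C)C[C@H](O)CC(=O)OCC | intermediate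
5 | pent-1-en-4-yne | C=CCC#C | starting material
6 | trimethylaluminium | C[Al](C)C | starting material
7 | formaldehyde (used as paraformaldehyde) | C=O | starting material
8 | dimethyl[(1E)-2-methylpenta-1,4-dien-1-yl]alane | C=CC/C(C)=C/[Al](C)C | intermediate (not isolated)
9 | (2E)-3-methylhexa-2,5-dien-1-ol | C=CC/C(C)=C/CO | intermediate
10 | (2E)-3-methylhexa-2,5-dien-1-yl (3S)-3-hydroxy-5-methylhex-5-enoate | C=C(C)C[C@H](O)CC(=O)OC/C=C(C)/CC=C | intermediate
11 | dilithium alkoxide–enolate of 10 (chelate, C6 cis to the enolate O–Li) | C=C(C)C[C@H](O[Li])/C=C(\O[Li])OC/C=C(C)/CC=C | intermediate (not isolated)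
12 | (2S,3S)-3-ethenyl-2-[(1S)-1-hydroxy-3-methylbut-3-en-1-yl]-3-methylhex-5-enoic acid | C=C[C@](C)(CC=C)[C@H](C(=O)O)[C@@H](O)CC(C)=C | intermediate
13 | TBS ester of 14 (silyl ether and silyl ester) | C=C[C@](C)(CC=C)[C@H](C(=O)O[Si](C)(C)C(C)(C)C)[C@@H](O[Si](C)(C)C(C)(C)C)CC(C)=C | intermediate (not isolated)
14 | (2S,3S)-2-[(1S)-1-(TBS-oxy)-3-methylbut-3-en-1-yl]-3-ethenyl-3-methylhex-5-enoic acid | C=C[C@](C)(CC=C)[C@H](C(=O)O)[C@@H](O[Si](C)(C)C(C)(C)C)CC(C)=C | intermediate
15 | (2R,3S)-2-[(1S)-1-(TBS-oxy)-3-methylbut-3-en-1-yl]-3-ethenyl-3-methylhex-5-en-1-ol | C=C[C@](C)(CC=C)[C@H](CO)[C@@H](O[Si](C)(C)C(C)(C)C)CC(C)=C | intermediate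
16 | [(1R,2S,7S)-7-(TBS-oxy)-2-ethenyl-2,5-dimethylcyclohept-4-en-1-yl]methanol | C=C[C@]1(C)CC=C(C)C[C@H](O[Si](C)(C)C(C)(C)C)[C@H]1CO | intermediate
17 | (1S,2S,7S)-7-(TBS-oxy)-2-ethenyl-2,5-dimethylcyclohept-4-ene-1-carbaldehyde | C=C[C@]1(C)CC=C(C)C[C@H](O[Si](C)(C)C(C)(C)C)[C@H]1C=O | intermediate
18 | (3aR,8S,8aS)-8-(TBS-oxy)-3a,6-dimethyl-3,3a,4,7,8,8a-hexahydroazulen-1(2H)-one (trans-fused) | O=C1CC[C@]2(C)CC=C(C)C[C@H](O[Si](C)(C)C(C)(C)C)[C@H]21 | intermediate
19 | isopropylmagnesium chloride | CC(C)[Mg]Cl | starting material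
20 | (1R,3aR,8S,8aS)-8-(TBS-oxy)-3a,6-dimethyl-1-(propan-2-yl)-1,2,3,3a,4,7,8,8a-octahydroazulen-1-ol | CC(C)[C@]1(O)CC[C@]2(C)CC=C(C)C[C@H](O[Si](C)(C)C(C)(C)C)[C@H]21 | intermediate
21 | (1R,3aR,8S,8aS)-3a,6-dimethyl-1-(propan-2-yl)-1,2,3,3a,4,7,8,8a-octahydroazulene-1,8-diol | CC(C)[C@]1(O)CC[C@]2(C)CC=C(C)C[C@H](O)[C@H]21 | intermediate
22 | (1R,4R,5S,6S,8R,9S)-8α,9α-epoxide of 21 (epoxide oxygen cis to the C6 hydroxyl; core numbering) | CC(C)[C@]1(O)CC[C@]2(C)C[C@@H]3O[C@]3(C)C[C@H](O)[C@H]21 | intermediate
23 | benzoyl chloride | O=C(Cl)c1ccccc1 | starting material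
24 | CNP0340059.1: trans-fused ring A/ring B core with 1β-CH3, 4β-OH, 4α-isopropyl, 6α-benzoyloxy, 8α,9α-epoxide and 8-CH3, (1R,4R,5S,6S,8R,9S) in core numbering | CC(C)[C@]1(O)CC[C@]2(C)C[C@@H]3O[C@]3(C)C[C@H](OC(=O)c3ccccc3)[C@H]21 | target

Total step count: 14. Longest linear sequence: 13 steps (1 → 2 → 4 → 10 → 12 → 14 → 15 → 16 → 17 → 18 → 20 → 21 → 22 → 24); step 3 supplies the side fragment 9.

Steps most likely to fail

Step 10. Decarbonylation of the acyl rhodium hydride, which ties the metal up as a carbonyl complex and stops turnover, may outrun insertion of the hindered vinyl group, or the α-branched formyl group may add too slowly. The fallback sets out from 17: vinylmagnesium bromide is added to the formyl group to give the divinyl carbinol F1 (both C4 epimers serve). Ring A is then closed between the two vinyl groups by ring-closing metathesis with RuCl2(=CHPh)(PCy3)(H2IMes) to give the cyclopentenol F2. Oxidation with Dess–Martin periodinane gives the enone F3, and 1,4-reduction with [CuH(PPh3)]6 comes back to the route at 18. In this detour C3 stems from the Grignard reagent and the former terminal vinyl carbon leaves as ethylene.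

Step 5. The dianion may fragment to a ketene and the dienyl alkoxide on warming before it rearranges, or the chelate may give too little facial control at C5. The fallback sets out from 10: the C6 hydroxyl is silylated (TBSOTf, 2,6-lutidine) to the silyl ether F4. LiN(iPr)2 with Me3SiCl as internal quench (THF/DMPU, −78 °C) converts it into the silyl ketene acetal F5 with C6 cis to OSiMe3. Warming brings about the Ireland–Claisen rearrangement through the same chair to the trimethylsilyl ester F6, and hydrolysis on work-up comes back to the route at 14, replacing steps 5 and 6. Facial control at C5 would then rest on allylic strain in the ketene acetal and could be lower than in the chelate.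

Step 11. Enolisation of the hindered ketone, followed by loss of the β-silyloxy group, or β-hydride transfer from the secondary Grignard reagent may compete with addition. The fallback sets out from 18: isopropenylmagnesium bromide (3) with CeCl3, a smaller nucleophile without β-hydrogen, is added from the same α face to give the isopropenyl carbinol F7. Hydrogenation with RhCl(PPh3)3 under H2, selective for the 1,1-disubstituted alkene over the trisubstituted C8=C9, comes back to the route at 20.

Further compounds

F1 | step 10 | divinyl carbinol from vinyl addition to the formyl group of 17 (C4 epimers) | C=C[C@]1(C)CC=C(C)C[C@H](O[Si](C)(C)C(C)(C)C)[C@H]1C(O)C=C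
F2 | step 10 | trans-fused cyclopentenol with C2=C3 and C4–OH (C4 epimers), C6 TBS ether | OC1C=C[C@]2(C)CC=C(C)C[C@H](O[Si](C)(C)C(C)(C)C)[C@H]21
F3 | step 10 | trans-fused cyclopentenone (C4 ketone, C2=C3), C6 TBS ether | O=C1C=C[C@]2(C)CC=C(C)C[C@H](O[Si](C)(C)C(C)(C)C)[C@H]21
F4 | step 5 | (2E)-3-methylhexa-2,5-dien-1-yl (3S)-3-(TBS-oxy)-5-methylhex-5-enoate | C=C(C)C[C@H](O[Si](C)(C)C(C)(C)C)CC(=O)OC/C=C(C)/CC=C
F5 | step 5 | trimethylsilyl ketene acetal of F4 with C6 cis to OSiMe3 | C=C(C)C[C@H](O[Si](C)(C)C(C)(C)C)/C=C(\O[Si](C)(C)C)OC/C=C(C)/CC=C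
F6 | step 5 | trimethylsilyl ester of 14 | C=C[C@](C)(CC=C)[C@H](C(=O)O[Si](C)(C)C)[C@@H](O[Si](C)(C)C(C)(C)C)CC(C)=C
F7 | step 11 | isopropenyl carbinol: 20 with prop-1-en-2-yl in place of isopropyl at C4 | C=C(C)[C@]1(O)CC[C@]2(C)CC=C(C)C[C@H](O[Si](C)(C)C(C)(C)C)[C@H]21
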